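**Retrosynthetic overview**
- Building blocks: A-ring ketone 4 (from arene 1 and acid chloride 2 through ketone 3) and B-ring aldehyde 6 (from 5). Both benzene rings are bought, not built.
- C–C union: 4 + 6 give the α-methoxychalcone 8 (through aldol adduct 7), which already holds every carbon and the future 3-OMe.
- Key disconnection: the O1–C2 bond of flavone 9, made from the phenol O–H and the enone β-carbon of 8 by oxidative C–O ring closure.
- Target 10 comes from 9 by one-pot removal of two benzyl ethers and the peri 5-O-methyl group.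
- Ring order: the pyranone (C ring) is the only ring formed, in step 4.

Assumption: the target has no stereocentre and is achiral, so no enantiocontrol is needed; 1, 2 and 5 are taken as catalogue chemicals.

**Step 1**
Reactants: 1 1,2,3,5-tetramethoxybenzene; 2 methoxyacetyl chloride
Product: 4 1-(2-hydroxy-3,4,6-trimethoxyphenyl)-2-methoxyethan-1-one, via tetramethoxyphenyl ketone 3 (not isolated)
Conditions: AlCl3 (2.5 equiv), Et2O, 0 °C → rt, 24 h; then 2 M HCl
Reagents that add atoms: none
Why: Friedel–Crafts acylation at one of the two equivalent activated CH positions is followed in the same pot by AlCl3-chelation-controlled ortho-demethylation, which cleaves the more crowded 2-OMe (between the acyl group and the 3-OMe) rather than the 6-OMe, as is usual for this arene with simple acyl chlorides.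

**Step 2**
Reactants: 5 2,4-dihydroxy-5-methoxybenzaldehyde
Product: 6 2,4-bis(benzyloxy)-5-methoxybenzaldehyde
Conditions: BnBr (2.4 equiv), K2CO3 (3 equiv), DMF, 60 °C, 6 h
Reagents that add atoms: benzyl bromide, BrCc1ccccc1
Why: Double Williamson etherification masks both phenols, which as phenoxides would otherwise deactivate the aldehyde towards the aldol step.

**Step 3**
Reactants: 4 1-(2-hydroxy-3,4,6-trimethoxyphenyl)-2-methoxyethan-1-one; 6 2,4-bis(benzyloxy)-5-methoxybenzaldehyde
Product: 8 (Z)-3-[2,4-bis(benzyloxy)-5-methoxyphenyl]-1-(2-hydroxy-3,4,6-trimethoxyphenyl)-2-methoxyprop-2-en-1-one, via aldol adduct 7 (not isolated)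
Conditions: KOH (50% aq., 10 equiv), EtOH, 0 °C → rt, 48 h; then cold AcOH to pH 5–6
Reagents that add atoms: none
Why: Claisen–Schmidt condensation, in which the α-methoxy methylene of 4 is the only enolisable position, 6 cannot enolise, and E1cB loss of water gives the enone as the thermodynamic Z isomer (aryl trans to the carbonyl), a geometry that is erased in step 4.

**Step 4**
Reactants: 8 (Z)-3-[2,4-bis(benzyloxy)-5-methoxyphenyl]-1-(2-hydroxy-3,4,6-trimethoxyphenyl)-2-methoxyprop-2-en-1-one
Product: 9 2-[2,4-bis(benzyloxy)-5-methoxyphenyl]-3,5,7,8-tetramethoxy-4H-chromen-4-one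
Conditions: Pd(TFA)2 (10 mol %), 5-nitro-1,10-phenanthroline (20 mol %), O2 (1 atm), DMSO, 100 °C
Reagents that add atoms: none
Why: Proposed new method: Pd(II)-catalysed aerobic dehydrogenative oxa-cyclisation of a 2'-hydroxy-α-alkoxychalcone, a trisubstituted α-heteroatom enone on which this reactivity has not been shown; the α-OMe makes the C=C a better π-donor to electrophilic Pd(II), the phenol adds 6-endo to the benzylic β-carbon by anti-oxypalladation (forming O1–C2), the resulting C3–Pd enolate has H-2 cis to Pd and cannot β-eliminate its α-OMe, so syn β-hydride elimination releases the 3-methoxyflavone and O2 reoxidises Pd(0); the closest known reaction types are the Wacker-type Pd(II) oxidative cyclisation of plain 2'-hydroxychalcones to flavones and the Pd(TFA)2/O2 α,β-dehydrogenation of chromanones, and the neutral conditions spare the benzyl ethers.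

**Step 5**
Reactants: 9 2-[2,4-bis(benzyloxy)-5-methoxyphenyl]-3,5,7,8-tetramethoxy-4H-chromen-4-one
Product: 10 5-hydroxy-2-(2,4-dihydroxy-5-methoxyphenyl)-3,7,8-trimethoxy-4H-chromen-4-one (5,2',4'-trihydroxy-3,7,8,5'-tetramethoxyflavone)
Conditions: BCl3 (1 M in CH2Cl2, 6 equiv), pentamethylbenzene (6 equiv), CH2Cl2, −78 → 0 °C, 2 h; then MeOH, aq. NaHCO3
Reagents that add atoms: none
Why: Lewis-acid ether cleavage, in which BCl3 removes aryl benzyl ethers at low temperature (benzyl cation trapped by pentamethylbenzene) and, on warming to 0 °C, the 5-OMe selectively through the six-membered boron chelate to the C4 carbonyl, while the 3-, 7-, 8- and 5'-OMe groups have no such peri chelation and survive.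

**Compound list**
1 | 1,2,3,5-tetramethoxybenzene | COc1cc(OC)c(OC)c(OC)c1 | starting material
2 | methoxyacetyl chloride | COCC(=O)Cl | starting material
3 | 2-methoxy-1-(2,3,4,6-tetramethoxyphenyl)ethan-1-one (tetramethoxyphenyl ketone formed in the flask in step 1) | COCC(=O)c1c(OC)cc(OC)c(OC)c1OC | intermediate
4 | 1-(2-hydroxy-3,4,6-trimethoxyphenyl)-2-methoxyethan-1-one | COCC(=O)c1c(OC)cc(OC)c(OC)c1O | intermediate
5 | 2,4-dihydroxy-5-methoxybenzaldehyde | COc1cc(C=O)c(O)cc1O | starting material
6 | 2,4-bis(benzyloxy)-5-methoxybenzaldehyde | COc1cc(C=O)c(OCc2ccccc2)cc1OCc1ccccc1 | intermediate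
7 | 3-[2,4-bis(benzyloxy)-5-methoxyphenyl]-3-hydroxy-1-(2-hydroxy-3,4,6-trimethoxyphenyl)-2-methoxypropan-1-one (aldol adduct formed in the flask in step 3; racemic mixture of diastereomers, both stereocentres lost on dehydration) | COC(C(O)c1cc(OC)c(OCc2ccccc2)cc1OCc1ccccc1)C(=O)c1c(O)c(OC)c(OC)cc1OC | intermediate
8 | (Z)-3-[2,4-bis(benzyloxy)-5-methoxyphenyl]-1-(2-hydroxy-3,4,6-trimethoxyphenyl)-2-methoxyprop-2-en-1-one | CO/C(=C\c1cc(OC)c(OCc2ccccc2)cc1OCc1ccccc1)C(=O)c1c(O)c(OC)c(OC)cc1OC | intermediate
9 | 2-[2,4-bis(benzyloxy)-5-methoxyphenyl]-3,5,7,8-tetramethoxy-4H-chromen-4-one | COc1cc(-c2oc3c(OC)c(OC)cc(OC)c3c(=O)c2OC)c(OCc2ccccc2)cc1OCc1ccccc1 | intermediate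
10 | 5-hydroxy-2-(2,4-dihydroxy-5-methoxyphenyl)-3,7,8-trimethoxy-4H-chromen-4-one (achiral) | COc1cc(-c2oc3c(OC)c(OC)cc(O)c3c(=O)c2OC)c(O)cc1O | target

**Totals**
Total step count: 5. Longest linear sequence: 4 steps (step 1 or 2, then steps 3, 4, 5).

**Steps most likely to fail**

Step 4 (the proposed new oxidative ring closure). Risks are a stalled Pd enolate, oxidation of the electron-rich phenol, or poor turnover. The fallback uses known chemistry and separates ring closure from oxidation. It sets out from 8: sodium acetate in refluxing ethanol closes the ring by plain oxa-Michael addition to give racemic trans-(2R,3R)-2-[2,4-bis(benzyloxy)-5-methoxyphenyl]-3,5,7,8-tetramethoxychroman-4-one F4. DDQ in refluxing dioxane then dehydrogenates C2–C3, and the sequence comes back to the route at 9.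

Step 3 (Claisen–Schmidt). The ketone is hindered and chelated, and the aldehyde is electron-rich and ortho-substituted, so conversion may be low. The fallback replaces the aldol logic by a Baker–Venkataraman sequence and sets out from 4 and 6. Pinnick oxidation of 6 (NaClO2, NaH2PO4, 2-methyl-2-butene, t-BuOH/H2O) gives 2,4-bis(benzyloxy)-5-methoxybenzoic acid F1. Steglich esterification of F1 with phenol 4 (EDC·HCl, DMAP, CH2Cl2) gives 2-(2-methoxyacetyl)-3,5,6-trimethoxyphenyl 2,4-bis(benzyloxy)-5-methoxybenzoate F2. Powdered KOH in pyridine at 50 °C effects the acyl migration to 1-[2,4-bis(benzyloxy)-5-methoxyphenyl]-3-(2-hydroxy-3,4,6-trimethoxyphenyl)-2-methoxypropane-1,3-dione F3. Cyclodehydration in AcOH/NaOAc at reflux then comes back to the route at 9, so step 4 is bypassed as well.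

Step 5 (one-pot triple dealkylation). Risks are partial loss of the 3- or 8-OMe, incomplete 5-demethylation, or C-benzylation of the electron-rich rings. The fallback separates the two events with mechanistically different reactions and sets out from 9. Hydrogenolysis (H2, 10 % Pd/C, EtOAc/MeOH, rt) gives 2-(2,4-dihydroxy-5-methoxyphenyl)-3,5,7,8-tetramethoxy-4H-chromen-4-one F5. Anhydrous AlCl3 in MeCN (rt to 50 °C, then 2 M HCl) then cleaves only the chelated 5-OMe and comes back to the route at 10.

**Further compounds**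
F1 | step 3 | 2,4-bis(benzyloxy)-5-methoxybenzoic acid | COc1cc(C(=O)O)c(OCc2ccccc2)cc1OCc1ccccc1
F2 | step 3 | 2-(2-methoxyacetyl)-3,5,6-trimethoxyphenyl 2,4-bis(benzyloxy)-5-methoxybenzoate | COCC(=O)c1c(OC)cc(OC)c(OC)c1OC(=O)c1cc(OC)c(OCc2ccccc2)cc1OCc1ccccc1
F3 | step 3 | 1-[2,4-bis(benzyloxy)-5-methoxyphenyl]-3-(2-hydroxy-3,4,6-trimethoxyphenyl)-2-methoxypropane-1,3-dione (racemic, enolisable) | COC(C(=O)c1c(O)c(OC)c(OC)cc1OC)C(=O)c1cc(OC)c(OCc2ccccc2)cc1OCc1ccccc1
F4 | step 4 | rac-(2R,3R)-2-[2,4-bis(benzyloxy)-5-methoxyphenyl]-3,5,7,8-tetramethoxychroman-4-one (trans; one enantiomer drawn) | O=C1[C@H](OC)[C@@H](c2cc(OC)c(OCc3ccccc3)cc2OCc2ccccc2)Oc2c(OC)c(OC)cc(OC)c12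
F5 | step 5 | 2-(2,4-dihydroxy-5-methoxyphenyl)-3,5,7,8-tetramethoxy-4H-chromen-4-one | COc1cc(-c2oc3c(OC)c(OC)cc(OC)c3c(=O)c2OC)c(O)cc1O
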